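Ring A is made rather than alkylated: a Danheiser benzannulation between 3-methoxycyclobutenone and a triisopropylsilyl ynol ether forms the C2'–C3' and C4'–C5' bonds and closes ring A in one neutral, thermal operation. The step exploits the substitution pattern of ring A: oxygen on C2', C4' and C6', with the C1-bearing C3' flanked on both sides by oxygenated carbons. The ynol ether already carries C1 with ring C, both stereocentres (C1 and C5) and the E-C2=C3 chain, assembled by iridium-catalysed allylic alkynylation, Keck allylation and cross-metathesis. Silylation, iodination, magnesiation, cinnamaldehyde addition, oxidation and one global desilylation then complete the chalcone.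

Key step: step 11

Locants: C1–C7 are the heptenyl chain (C1 the diaryl methine, C5 the carbinol), C1'–C6' are ring A (C1' carries the acyl group), and ring C is the 4-hydroxyphenyl on C1. In names, Q stands for (1R,2E,5R)-5-(tert-butyldimethylsiloxy)-7-phenyl-1-[4-(triisopropylsiloxy)phenyl]hept-2-en-1-yl.

Assumption: the (R)-configured phosphoramidite–olefin ligand in step 5 is taken to deliver the alkynyl group to the Re face of the benzylic allyl terminus; should the sense prove opposite, the mirror-image ligand is used with no other change.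

Design remarks: the ring C phenol is carried as a TIPS ether, because an aryl TBS ether would not survive the bifluoride of step 5. The alkynyl-TMS group is removed with catalytic AgNO3 and not with carbonate in methanol, because a 3-aryl-1,4-enyne is prone to base-mediated isomerisation to the allene.

Step 1
Reactants: 1 3-ethoxycyclobut-2-en-1-one
Product: 2 3-methoxycyclobut-2-en-1-one
Conditions: MeOH (solvent), camphorsulfonic acid (cat.), 3 Å MS, rt
Reagents that add atoms: methanol, CO
Why: Acid-catalysed transetherification of a vinylogous ester, in which methanol adds at C3 of the protonated enone and ethanol leaves, should be driven to completion by the solvent excess.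

Step 2
Reactants: 3 4-hydroxybenzaldehyde
Product: 4 4-(triisopropylsiloxy)benzaldehyde
Conditions: TIPSCl, imidazole, DMF, rt
Reagents that add atoms: triisopropylsilyl chloride, CC(C)[Si](Cl)(C(C)C)C(C)C
Why: Standard phenol silylation gives an aryl TIPS ether robust enough for the bifluoride, acid and organometallic steps ahead.

Step 3
Reactants: 4 4-(triisopropylsiloxy)benzaldehyde
Product: 5 rac-1-[4-(triisopropylsiloxy)phenyl]prop-2-en-1-ol
Conditions: CH2=CHMgBr, THF, −78 → 0 °C; then H2O
Reagents that add atoms: vinylmagnesium bromide, C=C[Mg]Br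
Why: Grignard 1,2-addition to an aromatic aldehyde should give the racemic branched allylic alcohol, which the enantioconvergent step 5 accepts as such.

Step 4
Reactants: 6 trimethylsilylacetylene
Product: 9 potassium trifluoro[(trimethylsilyl)ethynyl]borate, via lithium (trimethylsilyl)acetylide 7 (not isolated), via lithium trimethoxy(alkynyl)borate 8 (not isolated)
Conditions: n-BuLi, THF, −78 °C; B(OMe)3, −78 → −20 °C; aq. KHF2, −20 °C → rt
Reagents that add atoms: trimethyl borate, COB(OC)OC; potassium hydrogen difluoride, [K+].[F-].F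
Why: Alkyne deprotonation, borylation of the acetylide and fluoride exchange (standard alkynyltrifluoroborate synthesis) should give the bench-stable alkynyl donor.

Step 5
Reactants: 5 rac-1-[4-(triisopropylsiloxy)phenyl]prop-2-en-1-ol; 9 potassium trifluoro[(trimethylsilyl)ethynyl]borate
Product: 10 triisopropyl{4-[(3R)-5-(trimethylsilyl)pent-1-en-4-yn-3-yl]phenoxy}silane
Conditions: [Ir(cod)Cl]2 (4 mol %), (R)-BINOL-derived dibenzazepine phosphoramidite–olefin ligand (16 mol %), KHF2, CF3CO2H, n-Bu4NBr, 1,4-dioxane, rt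
Reagents that add atoms: none
Why: Iridium-catalysed enantioselective allylic alkynylation of a racemic aryl vinyl carbinol proceeds through an (η3-allyl)Ir intermediate whose benzylic terminus is attacked on the face dictated by the chiral ligand, which should set C1 as (R) and leave the vinyl group for metathesis.

Step 6
Reactants: 11 3-phenylpropanal
Product: 12 (R)-1-phenylhex-5-en-3-ol
Conditions: allylSnBu3, Ti(OiPr)4 (10 mol %), (S)-BINOL (20 mol %), 4 Å MS, CH2Cl2, −20 °C; then H2O
Reagents that add atoms: allyltributylstannane, C=CC[Sn](CCCC)(CCCC)CCCC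
Why: In the Keck asymmetric allylation the (S)-BINOL/Ti(OiPr)4 complex should expose the Si face of the aldehyde to the allylstannane, which sets C5 as (R).

Step 7
Reactants: 12 (R)-1-phenylhex-5-en-3-ol
Product: 13 (R)-tert-butyldimethyl[(1-phenylhex-5-en-3-yl)oxy]silane
Conditions: TBSCl, imidazole, DMF, rt
Reagents that add atoms: tert-butyldimethylsilyl chloride, CC(C)(C)[Si](C)(C)Cl
Why: Standard silylation of a secondary alcohol gives a TBS ether that should last until the final fluoride step.

Step 8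
Reactants: 10 triisopropyl{4-[(3R)-5-(trimethylsilyl)pent-1-en-4-yn-3-yl]phenoxy}silane; 13 (R)-tert-butyldimethyl[(1-phenylhex-5-en-3-yl)oxy]silane
Product: 14 (3R,4E,7R)-7-(tert-butyldimethylsiloxy)-9-phenyl-3-[4-(triisopropylsiloxy)phenyl]-1-(trimethylsilyl)non-4-en-1-yne
Conditions: 13 (3 equiv), second-generation Hoveyda–Grubbs catalyst (H2IMes)Cl2Ru=CH(C6H4-2-OiPr) (5 mol %), 1,4-benzoquinone (10 mol %), CH2Cl2, 40 °C
Reagents that add atoms: none
Why: Olefin cross-metathesis between an allylically branched alkene that homodimerises slowly and an excess of an unhindered partner should be E-selective, with the silyl-capped alkyne staying out of enyne metathesis and benzoquinone suppressing Ru–H isomerisation.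

Step 9
Reactants: 14 (3R,4E,7R)-7-(tert-butyldimethylsiloxy)-9-phenyl-3-[4-(triisopropylsiloxy)phenyl]-1-(trimethylsilyl)non-4-en-1-yne
Product: 15 (3S,4E,7R)-7-(tert-butyldimethylsiloxy)-9-phenyl-3-[4-(triisopropylsiloxy)phenyl]non-4-en-1-yne (same spatial arrangement at C3; only the CIP ranking changes)
Conditions: AgNO3 (10 mol %), MeOH/H2O/CH2Cl2, rt, dark
Reagents that add atoms: none
Why: Silver-catalysed protodesilylation of an alkynylsilane runs through an alkynylsilver species (RC≡CAg) under neutral conditions, so the aryl silyl ether and the base-labile C1–H should both be untouched.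

Step 10
Reactants: 15 (3S,4E,7R)-7-(tert-butyldimethylsiloxy)-9-phenyl-3-[4-(triisopropylsiloxy)phenyl]non-4-en-1-yne
Product: 18 (3R,4E,7R)-7-(tert-butyldimethylsiloxy)-9-phenyl-1-(triisopropylsiloxy)-3-[4-(triisopropylsiloxy)phenyl]non-4-en-1-yne, via lithium acetylide 16 (not isolated), via lithium ynolate 17 (not isolated)
Conditions: LiN(SiMe3)2 (2.1 equiv), THF, −78 °C; t-BuOOH (1.05 equiv), −78 → 0 °C; TIPSOTf, −78 °C
Reagents that add atoms: tert-butyl hydroperoxide (as its lithium salt), CC(C)(C)OO; triisopropylsilyl triflate, CC(C)[Si](OS(=O)(=O)C(F)(F)F)(C(C)C)C(C)C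
Why: Oxidation of a lithium acetylide by lithium tert-butyl peroxide gives the lithium ynolate, which the bulky silyl triflate should trap on oxygen, and as long as the substrate is an acetylide or ynolate anion the C1–H is shielded from deprotonation.

Step 11
Reactants: 18 (3R,4E,7R)-7-(tert-butyldimethylsiloxy)-9-phenyl-1-(triisopropylsiloxy)-3-[4-(triisopropylsiloxy)phenyl]non-4-en-1-yne; 2 3-methoxycyclobut-2-en-1-one
Product: 23 5-methoxy-2-Q-3-(triisopropylsiloxy)phenol, via methoxyvinylketene 19 (not isolated), via vinylcyclobutenone 20 (not isolated), via dienylketene 21 (not isolated), via cyclohexadienone 22 (not isolated)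
Conditions: 2 (1.5 equiv, two portions), toluene, 80 → 110 °C, sealed tube
Reagents that add atoms: none
Why: Thermal 4π opening of 2 gives vinylketene 19, which adds [2+2] to the electron-rich ynol ether to give cyclobutenone 20; this opens to dienylketene 21, which cyclises to 22 and tautomerises to phenol 23. The closest known reaction type is the Danheiser benzannulation of cyclobutenones with siloxyalkynes to resorcinol monosilyl ethers. Ring A is closed by thermal disrotatory 6π electrocyclisation of the dienylketene (C1'–C2' bond), after the cycloaddition has made C2'–C3' and C4'–C5'. No stereocentre is created: C1 and C5 are spectators and the transient ring stereocentre of 20 disappears on ring opening. The selectivity needed is regiochemical and is secured by the polarisation of the ynol ether, whose nucleophilic carbon (the one bearing C1) bonds to the ketene carbonyl carbon, so the chain ends between the new hydroxyl and the siloxy carbon. The neutral medium should leave the skipped enyne and the C1–H intact.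

Step 12
Reactants: 23 5-methoxy-2-Q-3-(triisopropylsiloxy)phenol
Product: 24 5-methoxy-2-Q-1,3-bis(triisopropylsiloxy)benzene
Conditions: TIPSOTf, 2,6-lutidine, CH2Cl2, 0 °C → rt
Reagents that add atoms: triisopropylsilyl triflate, CC(C)[Si](OS(=O)(=O)C(F)(F)F)(C(C)C)C(C)C
Why: Silylation of the remaining phenol with a silyl triflate makes the two oxygen substituents flanking C3' identical, so the two open positions of ring A become equivalent and phenol-assisted iodoetherification of the C2=C3 alkene is excluded.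

Step 13
Reactants: 24 5-methoxy-2-Q-1,3-bis(triisopropylsiloxy)benzene
Product: 25 4-iodo-5-methoxy-2-Q-1,3-bis(triisopropylsiloxy)benzene
Conditions: NIS (1.05 equiv), MeCN/CH2Cl2, 0 °C → rt, dark
Reagents that add atoms: N-iodosuccinimide, O=C1CCC(=O)N1I
Why: Electrophilic aromatic iodination should take place on the trioxygenated ring A, by far the most electron-rich site, at either of its two equivalent C–H positions, with one equivalent of reagent limiting it to mono-substitution.

Step 14
Reactants: 25 4-iodo-5-methoxy-2-Q-1,3-bis(triisopropylsiloxy)benzene; 26 (E)-cinnamaldehyde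
Product: 28 (E)-1-[6-methoxy-3-Q-2,4-bis(triisopropylsiloxy)phenyl]-3-phenylprop-2-en-1-ol (both carbinol epimers), via arylmagnesium chloride 27 (not isolated)
Conditions: i-PrMgCl·LiCl, THF, −20 → 0 °C; 26, −40 → 0 °C; then pH 7 buffer
Reagents that add atoms: none
Why: Iodine–magnesium exchange with i-PrMgCl·LiCl gives an aryl Grignard reagent that tolerates silyl ethers and should add 1,2 to the enal; the new carbinol centre is uncontrolled and is erased in step 15.

Step 15
Reactants: 28 (E)-1-[6-methoxy-3-Q-2,4-bis(triisopropylsiloxy)phenyl]-3-phenylprop-2-en-1-ol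
Product: 29 (E)-1-[6-methoxy-3-Q-2,4-bis(triisopropylsiloxy)phenyl]-3-phenylprop-2-en-1-one
Conditions: MnO2, CH2Cl2, rt
Reagents that add atoms: none
Why: MnO2 oxidation of an allylic and benzylic alcohol under neutral conditions should give the chalcone ketone without touching the C1–H or the isolated alkene.

Step 16
Reactants: 29 (E)-1-[6-methoxy-3-Q-2,4-bis(triisopropylsiloxy)phenyl]-3-phenylprop-2-en-1-one
Product: 30 (E)-1-{2,4-dihydroxy-3-[(1R,2E,5R)-5-hydroxy-1-(4-hydroxyphenyl)-7-phenylhept-2-en-1-yl]-6-methoxyphenyl}-3-phenylprop-2-en-1-one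
Conditions: Bu4NF, AcOH, THF, 0 °C → rt
Reagents that add atoms: none
Why: Fluoride-mediated desilylation, buffered with acetic acid so that free phenoxides cannot trigger chalcone-to-flavanone cyclisation, should remove the three aryl TIPS groups and the secondary TBS ether in one operation.

Compound list
1 | 3-ethoxycyclobut-2-en-1-one | CCOC1=CC(=O)C1 | starting material
2 | 3-methoxycyclobut-2-en-1-one | COC1=CC(=O)C1 | intermediate
3 | 4-hydroxybenzaldehyde | O=Cc1ccc(O)cc1 | starting material
4 | 4-(triisopropylsiloxy)benzaldehyde | O=Cc1ccc(O[Si](C(C)C)(C(C)C)C(C)C)cc1 | intermediate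
5 | rac-1-[4-(triisopropylsiloxy)phenyl]prop-2-en-1-ol | C=CC(O)c1ccc(O[Si](C(C)C)(C(C)C)C(C)C)cc1 | intermediate
6 | trimethylsilylacetylene | C#C[Si](C)(C)C | starting material
7 | lithium (trimethylsilyl)acetylide | [Li]C#C[Si](C)(C)C | intermediate (not isolated)
8 | lithium trimethoxy[(trimethylsilyl)ethynyl]borate | [Li+].CO[B-](OC)(OC)C#C[Si](C)(C)C | intermediate (not isolated)
9 | potassium trifluoro[(trimethylsilyl)ethynyl]borate | [K+].F[B-](F)(F)C#C[Si](C)(C)C | intermediate
10 | triisopropyl{4-[(3R)-5-(trimethylsilyl)pent-1-en-4-yn-3-yl]phenoxy}silane | C[Si](C)(C)C#C[C@H](C=C)c1ccc(O[Si](C(C)C)(C(C)C)C(C)C)cc1 | intermediate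
11 | 3-phenylpropanal | O=CCCc1ccccc1 | starting material
12 | (R)-1-phenylhex-5-en-3-ol | C=CC[C@H](O)CCc1ccccc1 | intermediate
13 | (R)-tert-butyldimethyl[(1-phenylhex-5-en-3-yl)oxy]silane | C=CC[C@H](O[Si](C)(C)C(C)(C)C)CCc1ccccc1 | intermediate
14 | (3R,4E,7R)-7-(tert-butyldimethylsiloxy)-9-phenyl-3-[4-(triisopropylsiloxy)phenyl]-1-(trimethylsilyl)non-4-en-1-yne | C[Si](C)(C)C#C[C@H](/C=C/C[C@H](O[Si](C)(C)C(C)(C)C)CCc1ccccc1)c1ccc(O[Si](C(C)C)(C(C)C)C(C)C)cc1 | intermediate
15 | (3S,4E,7R)-7-(tert-butyldimethylsiloxy)-9-phenyl-3-[4-(triisopropylsiloxy)phenyl]non-4-en-1-yne | C#C[C@H](/C=C/C[C@H](O[Si](C)(C)C(C)(C)C)CCc1ccccc1)c1ccc(O[Si](C(C)C)(C(C)C)C(C)C)cc1 | intermediate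
16 | lithium acetylide of 15 | [Li]C#C[C@H](/C=C/C[C@H](O[Si](C)(C)C(C)(C)C)CCc1ccccc1)c1ccc(O[Si](C(C)C)(C(C)C)C(C)C)cc1 | intermediate (not isolated)
17 | lithium ynolate (1-oxido analogue of 15) | [Li]OC#C[C@H](/C=C/C[C@H](O[Si](C)(C)C(C)(C)C)CCc1ccccc1)c1ccc(O[Si](C(C)C)(C(C)C)C(C)C)cc1 | intermediate (not isolated)
18 | (3R,4E,7R)-7-(tert-butyldimethylsiloxy)-9-phenyl-1-(triisopropylsiloxy)-3-[4-(triisopropylsiloxy)phenyl]non-4-en-1-yne | CC(C)[Si](C(C)C)(C(C)C)OC#C[C@H](/C=C/C[C@H](O[Si](C)(C)C(C)(C)C)CCc1ccccc1)c1ccc(O[Si](C(C)C)(C(C)C)C(C)C)cc1 | intermediate (key-step precursor)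
19 | 3-methoxybuta-1,3-dien-1-one (methoxyvinylketene) | C=C(OC)C=C=O | intermediate (not isolated)
20 | 4-(1-methoxyethenyl)-2-Q-3-(triisopropylsiloxy)cyclobut-2-en-1-one (epimers at C4) | C=C(OC)C1C(O[Si](C(C)C)(C(C)C)C(C)C)=C([C@H](/C=C/C[C@H](O[Si](C)(C)C(C)(C)C)CCc2ccccc2)c2ccc(O[Si](C(C)C)(C(C)C)C(C)C)cc2)C1=O | intermediate (not isolated)
21 | 5-methoxy-2-Q-3-(triisopropylsiloxy)hexa-1,3,5-trien-1-one (ketene carbon and methoxyvinyl group cis across C3=C4) | C=C(OC)/C=C(O[Si](C(C)C)(C(C)C)C(C)C)\C(=C=O)[C@H](/C=C/C[C@H](O[Si](C)(C)C(C)(C)C)CCc1ccccc1)c1ccc(O[Si](C(C)C)(C(C)C)C(C)C)cc1 | intermediate (not isolated)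
22 | 5-methoxy-2-Q-3-(triisopropylsiloxy)cyclohexa-2,4-dien-1-one | COC1=CC(O[Si](C(C)C)(C(C)C)C(C)C)=C([C@H](/C=C/C[C@H](O[Si](C)(C)C(C)(C)C)CCc2ccccc2)c2ccc(O[Si](C(C)C)(C(C)C)C(C)C)cc2)C(=O)C1 | intermediate (not isolated)
23 | 5-methoxy-2-Q-3-(triisopropylsiloxy)phenol | COc1cc(O)c([C@H](/C=C/C[C@H](O[Si](C)(C)C(C)(C)C)CCc2ccccc2)c2ccc(O[Si](C(C)C)(C(C)C)C(C)C)cc2)c(O[Si](C(C)C)(C(C)C)C(C)C)c1 | intermediate (key-step product)
24 | 5-methoxy-2-Q-1,3-bis(triisopropylsiloxy)benzene | COc1cc(O[Si](C(C)C)(C(C)C)C(C)C)c([C@H](/C=C/C[C@H](O[Si](C)(C)C(C)(C)C)CCc2ccccc2)c2ccc(O[Si](C(C)C)(C(C)C)C(C)C)cc2)c(O[Si](C(C)C)(C(C)C)C(C)C)c1 | intermediate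
25 | 4-iodo-5-methoxy-2-Q-1,3-bis(triisopropylsiloxy)benzene | COc1cc(O[Si](C(C)C)(C(C)C)C(C)C)c([C@H](/C=C/C[C@H](O[Si](C)(C)C(C)(C)C)CCc2ccccc2)c2ccc(O[Si](C(C)C)(C(C)C)C(C)C)cc2)c(O[Si](C(C)C)(C(C)C)C(C)C)c1I | intermediate
26 | (E)-cinnamaldehyde | O=C/C=C/c1ccccc1 | starting material
27 | [6-methoxy-3-Q-2,4-bis(triisopropylsiloxy)phenyl]magnesium chloride | COc1cc(O[Si](C(C)C)(C(C)C)C(C)C)c([C@H](/C=C/C[C@H](O[Si](C)(C)C(C)(C)C)CCc2ccccc2)c2ccc(O[Si](C(C)C)(C(C)C)C(C)C)cc2)c(O[Si](C(C)C)(C(C)C)C(C)C)c1[Mg]Cl | intermediate (not isolated)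
28 | (E)-1-[6-methoxy-3-Q-2,4-bis(triisopropylsiloxy)phenyl]-3-phenylprop-2-en-1-ol (both carbinol epimers) | COc1cc(O[Si](C(C)C)(C(C)C)C(C)C)c([C@H](/C=C/C[C@H](O[Si](C)(C)C(C)(C)C)CCc2ccccc2)c2ccc(O[Si](C(C)C)(C(C)C)C(C)C)cc2)c(O[Si](C(C)C)(C(C)C)C(C)C)c1C(O)/C=C/c1ccccc1 | intermediate
29 | (E)-1-[6-methoxy-3-Q-2,4-bis(triisopropylsiloxy)phenyl]-3-phenylprop-2-en-1-one | COc1cc(O[Si](C(C)C)(C(C)C)C(C)C)c([C@H](/C=C/C[C@H](O[Si](C)(C)C(C)(C)C)CCc2ccccc2)c2ccc(O[Si](C(C)C)(C(C)C)C(C)C)cc2)c(O[Si](C(C)C)(C(C)C)C(C)C)c1C(=O)/C=C/c1ccccc1 | intermediate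
30 | (E)-1-{2,4-dihydroxy-3-[(1R,2E,5R)-5-hydroxy-1-(4-hydroxyphenyl)-7-phenylhept-2-en-1-yl]-6-methoxyphenyl}-3-phenylprop-2-en-1-one | COc1cc(O)c([C@H](/C=C/C[C@H](O)CCc2ccccc2)c2ccc(O)cc2)c(O)c1C(=O)/C=C/c1ccccc1 | target

Total step count: 16.
Longest linear sequence: 12 steps (steps 2, 3, 5, 8, 9, 10, 11, 12, 13, 14, 15, 16).

Steps most likely to fail

Step 11. The vinylogous-ester stabilisation of 2 may push its ring opening to temperatures at which the ynol ether rearranges, or at which the vinylketene dimerises or acylates the product phenol. The fallback generates the same vinylketene at room temperature by photochemical Wolff rearrangement (the second-generation form of the Danheiser benzannulation). Commercial 3,3-dimethoxybutan-2-one would lose methanol under acid catalysis (TsOH, distillation) to give 3-methoxybut-3-en-2-one F1. Its lithium enolate (LiN(SiMe3)2) would be trifluoroacetylated with CF3CO2CH2CF3 to 1,1,1-trifluoro-5-methoxyhex-5-ene-2,4-dione F2, and diazo transfer (MsN3, Et3N, H2O, MeCN) would give 1-diazo-3-methoxybut-3-en-2-one F3. The fallback sets out from siloxyalkyne 18: irradiation of F3 with 18 in CH2Cl2 should give 19 and then cyclobutenone 20, and brief warming to 80 °C should carry 20 through 21 and 22 to phenol 23, where the route is rejoined.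

Step 10. During the time at 0 °C that the acetylide oxidation needs, proton transfer at the propargylic, allylic and benzylic C1–H could cause propargyl–allenyl isomerisation or racemisation, and C-silylation of the ynolate could give a silylketene. The fallback reaches the ynolate by sulfonate cleavage at −78 °C. It sets out from alkyne 15: PhI(OH)OTs (CH2Cl2, desiccant) should give the alkynyl(phenyl)iodonium tosylate F4, and CuOTf (cat.) in MeCN should rearrange it to the alkynyl tosylate F5. MeLi at −78 °C attacks sulfur and releases lithium ynolate 17 within minutes, which TIPSOTf traps cold as 18, where the route is rejoined.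

Step 13. The ring position to be iodinated is flanked by a TIPS ether, so substitution may be slow enough for ring C or the alkene to compete, or over-iodination may occur; the same crowding could slow the exchange in step 14. The fallback introduces the acyl carbon by formylation directed by the free phenol. It sets out from phenol 23: MgCl2, Et3N and paraformaldehyde (MeCN, reflux; Casnati–Skattebøl ortho-formylation) should give 2-hydroxy-6-methoxy-3-Q-4-(triisopropylsiloxy)benzaldehyde F6. (E)-PhCH=CHMgBr (2.5 equiv, THF, −78 → 0 °C) should add to give 2-[(E)-1-hydroxy-3-phenylprop-2-en-1-yl]-3-methoxy-6-Q-5-(triisopropylsiloxy)phenol F7. MnO2 should oxidise the carbinol to (E)-1-[2-hydroxy-6-methoxy-3-Q-4-(triisopropylsiloxy)phenyl]-3-phenylprop-2-en-1-one F8, and Bu4NF/AcOH should then give target 30 directly, replacing steps 12–16 by four steps.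

Further compounds
F1 | step 11 | 3-methoxybut-3-en-2-one | C=C(OC)C(C)=O
F2 | step 11 | 1,1,1-trifluoro-5-methoxyhex-5-ene-2,4-dione | C=C(OC)C(=O)CC(=O)C(F)(F)F
F3 | step 11 | 1-diazo-3-methoxybut-3-en-2-one | C=C(OC)C(=O)C=[N+]=[N-]
F4 | step 10 | alkynyl(phenyl)iodonium tosylate derived from 15 | Cc1ccc(cc1)S(=O)(=O)[O-].c1ccc(cc1)[I+]C#C[C@H](/C=C/C[C@H](O[Si](C)(C)C(C)(C)C)CCc1ccccc1)c1ccc(O[Si](C(C)C)(C(C)C)C(C)C)cc1
F5 | step 10 | alkynyl tosylate (1-tosyloxy analogue of 18) | Cc1ccc(cc1)S(=O)(=O)OC#C[C@H](/C=C/C[C@H](O[Si](C)(C)C(C)(C)C)CCc1ccccc1)c1ccc(O[Si](C(C)C)(C(C)C)C(C)C)cc1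
F6 | step 13 | 2-hydroxy-6-methoxy-3-Q-4-(triisopropylsiloxy)benzaldehyde | COc1cc(O[Si](C(C)C)(C(C)C)C(C)C)c([C@H](/C=C/C[C@H](O[Si](C)(C)C(C)(C)C)CCc2ccccc2)c2ccc(O[Si](C(C)C)(C(C)C)C(C)C)cc2)c(O)c1C=O
F7 | step 13 | 2-[(E)-1-hydroxy-3-phenylprop-2-en-1-yl]-3-methoxy-6-Q-5-(triisopropylsiloxy)phenol | COc1cc(O[Si](C(C)C)(C(C)C)C(C)C)c([C@H](/C=C/C[C@H](O[Si](C)(C)C(C)(C)C)CCc2ccccc2)c2ccc(O[Si](C(C)C)(C(C)C)C(C)C)cc2)c(O)c1C(O)/C=C/c1ccccc1
F8 | step 13 | (E)-1-[2-hydroxy-6-methoxy-3-Q-4-(triisopropylsiloxy)phenyl]-3-phenylprop-2-en-1-one | COc1cc(O[Si](C(C)C)(C(C)C)C(C)C)c([C@H](/C=C/C[C@H](O[Si](C)(C)C(C)(C)C)CCc2ccccc2)c2ccc(O[Si](C(C)C)(C(C)C)C(C)C)cc2)c(O)c1C(=O)/C=C/c1ccccc1
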